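**Strategy**

All three flavan units carry the same rings A and B and the same C2 configuration; they differ only in the oxygens at C3 and C4 of ring C. Everything therefore rests on one enantioenriched flav-3-ene, made by closing ring C through its O1–C2 bond: zerovalent palladium ionises a racemic 4-styryl-4H-1,3-benzodioxin-2-one, CO2 leaves, and the ring A phenoxide attacks the allyl terminus that is benzylic to ring B (C2), while the other terminus, benzylic to ring A, becomes C4. The C3=C4 bond left behind is oxidised on either face to give the terminal all-cis diol and two C4 electrophiles, which are joined at C6 by Friedel–Crafts couplings and debenzylated.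

Key step: step 5

Remark: α and β are used in the usual flavan sense (ring A on the left, O1 at the top, α below the plane); the ligand antipode in step 5 is to be fixed by a trial run.

**Route**

Step 1
Reactants: 1 1-(2,3,4-trihydroxyphenyl)ethan-1-one (gallacetophenone)
Product: 2 1-[3,4-bis(benzyloxy)-2-hydroxyphenyl]ethan-1-one
Conditions: BnBr (2.1 equiv), K2CO3 (2.2 equiv), acetone, reflux
Reagents that add atoms: benzyl bromide, BrCc1ccccc1
Why: Williamson etherification should alkylate only the 3- and 4-hydroxyls, because the 2-hydroxyl is locked in a hydrogen bond to the acetyl carbonyl and is the least nucleophilic.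

Step 2
Reactants: 2 1-[3,4-bis(benzyloxy)-2-hydroxyphenyl]ethan-1-one; 3 4-(benzyloxy)benzaldehyde
Product: 4 (E)-1-[3,4-bis(benzyloxy)-2-hydroxyphenyl]-3-[4-(benzyloxy)phenyl]prop-2-en-1-one
Conditions: KOH (aq. 50 %), EtOH/THF, rt; then cold dilute HCl
Reagents that add atoms: none
Why: Claisen–Schmidt condensation of the methyl ketone with the non-enolisable aldehyde should give the E-enone, the phenoxide in strong base holding the chalcone open against flavanone formation.

Step 3
Reactants: 4 (E)-1-[3,4-bis(benzyloxy)-2-hydroxyphenyl]-3-[4-(benzyloxy)phenyl]prop-2-en-1-one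
Product: 5 rac-(E)-1-[3,4-bis(benzyloxy)-2-hydroxyphenyl]-3-[4-(benzyloxy)phenyl]prop-2-en-1-ol
Conditions: NaBH4, CeCl3·7H2O, MeOH/THF, −20 °C; pH 7 buffer work-up, crude product used at once
Reagents that add atoms: none
Why: Luche 1,2-reduction should give the allylic alcohol without conjugate reduction, and the racemic carbinol centre is of no consequence because it is erased at the allylpalladium stage.

Step 4
Reactants: 5 rac-(E)-1-[3,4-bis(benzyloxy)-2-hydroxyphenyl]-3-[4-(benzyloxy)phenyl]prop-2-en-1-ol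
Product: 6 rac-7,8-bis(benzyloxy)-4-[(E)-2-[4-(benzyloxy)phenyl]ethenyl]-4H-1,3-benzodioxin-2-one
Conditions: 1,1'-carbonyldiimidazole (1.2 equiv), CH2Cl2, 0 °C to rt; rapid filtration through neutral alumina
Reagents that add atoms: 1,1'-carbonyldiimidazole, O=C(n1ccnc1)n1ccnc1
Why: Carbonylation of the 1,3-related phenol and benzylic alcohol should close the six-membered cyclic carbonate under neutral conditions, which masks the phenol and turns the carbinol oxygen into a leaving group in one operation.

Step 5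
Reactants: 6 rac-7,8-bis(benzyloxy)-4-[(E)-2-[4-(benzyloxy)phenyl]ethenyl]-4H-1,3-benzodioxin-2-one
Product: 7 (2S)-7,8-bis(benzyloxy)-2-[4-(benzyloxy)phenyl]-2H-chromene (2-aryl α)
Conditions: Pd2(dba)3·CHCl3 (2.5 mol %), TADDOL-derived N,N-dimethylphosphoramidite (10 mol %, antipode chosen for the 2S chromene), toluene, −20 to 0 °C, dilute
Reagents that add atoms: none
Why: Zerovalent palladium should ionise the benzylic-allylic C–O bond of the carbonate with inversion, CO2 is lost, and a zwitterionic η3-1,3-diarylallyl palladium phenoxide results. After π–σ–π isomerisation that places ring A anti, the phenoxide oxygen attacks the allyl terminus bearing ring B on the face opposite to palladium and closes ring C through O1–C2 in a 6-endo-trig mode, the 4-exo alternative at the near terminus being prohibitively strained. The closest known reaction type is the enantioselective palladium-catalysed intramolecular allylic etherification (Tsuji–Trost) that gives 2-aryl-2H-chromenes, run here in the decarboxylative mode known for vinyl-substituted cyclic carbonates and carbamates. The C2 stereocentre is set by the chiral phosphoramidite on palladium (catalyst control), and both enantiomers of 6 should converge because the diastereomeric allyl complexes interconvert faster than the ring closes. The step needs the catalysed path to outrun uncatalysed ionisation to the free ortho-quinone methide, whose thermal 6π closure is racemic; the neutral carbonate tether secures this, since no phenoxide exists off the metal, supported by the non-polar solvent and low temperature.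

Step 6
Reactants: 7 (2S)-7,8-bis(benzyloxy)-2-[4-(benzyloxy)phenyl]-2H-chromene
Product: 10 (2R,3R,4R)-7,8-bis(benzyloxy)-2-[4-(benzyloxy)phenyl]chromane-3,4-diol (2,3-cis-3,4-cis), via iodo acetate 8 (not isolated), via hydroxy acetate 9 (not isolated)
Conditions: I2 (1.05 equiv), AgOAc (2.2 equiv), AcOH/H2O, dark, rt to 50 °C; then K2CO3 (cat.), MeOH, rt
Reagents that add atoms: silver acetate, CC(=O)[O-].[Ag+]
Why: Woodward cis-hydroxylation should proceed by iodonium formation anti to the 2-aryl group, acetate capture at benzylic C4 and silver-assisted displacement of iodide by the neighbouring acetate to a cis-fused acetoxonium ion on the aryl face, so that hydrolysis and methanolysis deliver the diol syn to the aryl group with C3 and C4 set by C2 (substrate control).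

Step 7
Reactants: 7 (2S)-7,8-bis(benzyloxy)-2-[4-(benzyloxy)phenyl]-2H-chromene
Product: 11 (2R,3S,4S)-7,8-bis(benzyloxy)-2-[4-(benzyloxy)phenyl]chromane-3,4-diol (2,3-trans-3,4-cis)
Conditions: OsO4 (2 mol %), N-methylmorpholine N-oxide (1.3 equiv), acetone/H2O, rt
Reagents that add atoms: N-methylmorpholine N-oxide, C[N+]1([O-])CCOCC1; water, O
Why: Upjohn dihydroxylation should add both hydroxyls suprafacially to the face of the C3=C4 bond remote from the 2-aryl group, which sets C3 and C4 by substrate control.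

Step 8
Reactants: 10 (2R,3R,4R)-7,8-bis(benzyloxy)-2-[4-(benzyloxy)phenyl]chromane-3,4-diol; 11 (2R,3S,4S)-7,8-bis(benzyloxy)-2-[4-(benzyloxy)phenyl]chromane-3,4-diol
Product: 12 hexa-O-benzyl oritin-(4α→6)-epioritin-4α-ol, upper unit (2R,3S,4S), lower unit (2R,3R,4R)
Conditions: 11 added slowly to 10 (3 equiv) and BF3·OEt2 (1.5 equiv), CH2Cl2, −40 to 0 °C; excess 10 recovered
Reagents that add atoms: none
Why: In this Lewis-acid-mediated Friedel–Crafts coupling the pseudo-axial 4-hydroxyl of 11 should ionise to a benzylic cation stabilised by O1 and the 7-benzyloxy group, which C6 of 10 (para to O1, ortho to the 7-benzyloxy group) captures on the face trans to the 3-hydroxyl to set the 4α centre, while the equatorial 4-hydroxyl of 10 is stereoelectronically reluctant to ionise.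

Step 9
Reactants: 7 (2S)-7,8-bis(benzyloxy)-2-[4-(benzyloxy)phenyl]-2H-chromene
Product: 15 (2R,3R,4S)-7,8-bis(benzyloxy)-2-[4-(benzyloxy)phenyl]chromane-3,4-diol (2,3-cis-3,4-trans), via bromohydrin 13 (not isolated), via oxirane 14 (not isolated)
Conditions: N-bromosuccinimide (1.05 equiv), THF/H2O 4:1, 0 °C; then aq. NaOH, 0 °C; then AcOH to pH 5, rt
Reagents that add atoms: water, O
Why: Bromohydrin formation (bromonium anti to the 2-aryl group, water at benzylic C4), base-induced closure with inversion at C3 to the oxirane on the aryl face and acid-catalysed trans-diaxial hydrolysis at benzylic C4 should give the 3α,4β-diol, each new centre being relayed from C2 (substrate control).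

Step 10
Reactants: 12 hexa-O-benzyl oritin-(4α→6)-epioritin-4α-ol; 15 (2R,3R,4S)-7,8-bis(benzyloxy)-2-[4-(benzyloxy)phenyl]chromane-3,4-diol
Product: 16 nona-O-benzyl epioritin-(4β→6)-oritin-(4α→6)-epioritin-4α-ol, upper unit (2R,3R,4R), middle unit (2R,3S,4R), lower unit (2R,3R,4R)
Conditions: 15 added slowly to 12 (2 equiv) and BF3·OEt2 (1.5 equiv), CH2Cl2, −40 to 0 °C; excess 12 recovered
Reagents that add atoms: none
Why: In this second Friedel–Crafts coupling the cation from the axial 4β-hydroxyl of 15 should be attacked by C6 of the upper unit of 12, the only free position para to a ring oxygen, on the face trans to the axial 3-hydroxyl, which sets the 4β centre as is general for 2,3-cis flavanyl cations.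

Step 11
Reactants: 16 nona-O-benzyl epioritin-(4β→6)-oritin-(4α→6)-epioritin-4α-ol
Product: 17 epioritin-(4β→6)-oritin-(4α→6)-epioritin-4α-ol (target)
Conditions: H2 (1 atm), Pd(OH)2/C, THF/MeOH/H2O, rt, stopped as soon as debenzylation is complete
Reagents that add atoms: none
Why: Catalytic hydrogenolysis should cleave the nine benzyl ethers faster than the interflavan C–C bonds or the equatorial benzylic 4-hydroxyl of the lower unit, so no stereocentre is touched.

**Compound list**

1 | 1-(2,3,4-trihydroxyphenyl)ethan-1-one | CC(=O)c1ccc(O)c(O)c1O | starting material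
2 | 1-[3,4-bis(benzyloxy)-2-hydroxyphenyl]ethan-1-one | CC(=O)c1ccc(OCc2ccccc2)c(OCc2ccccc2)c1O | intermediate
3 | 4-(benzyloxy)benzaldehyde | O=Cc1ccc(OCc2ccccc2)cc1 | starting material
4 | (E)-1-[3,4-bis(benzyloxy)-2-hydroxyphenyl]-3-[4-(benzyloxy)phenyl]prop-2-en-1-one | O=C(/C=C/c1ccc(OCc2ccccc2)cc1)c1ccc(OCc2ccccc2)c(OCc2ccccc2)c1O | intermediate
5 | rac-(E)-1-[3,4-bis(benzyloxy)-2-hydroxyphenyl]-3-[4-(benzyloxy)phenyl]prop-2-en-1-ol | OC(/C=C/c1ccc(OCc2ccccc2)cc1)c1ccc(OCc2ccccc2)c(OCc2ccccc2)c1O | intermediate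
6 | rac-7,8-bis(benzyloxy)-4-[(E)-2-[4-(benzyloxy)phenyl]ethenyl]-4H-1,3-benzodioxin-2-one | O=C1Oc2c(ccc(OCc5ccccc5)c2OCc5ccccc5)C(/C=C/c3ccc(OCc5ccccc5)cc3)O1 | intermediate
7 | (2S)-7,8-bis(benzyloxy)-2-[4-(benzyloxy)phenyl]-2H-chromene | c1cc2c(c(OCc5ccccc5)c1OCc5ccccc5)O[C@H](c3ccc(OCc5ccccc5)cc3)C=C2 | intermediate
8 | (2R,3R,4R)-7,8-bis(benzyloxy)-2-[4-(benzyloxy)phenyl]-3-iodochroman-4-yl acetate (3β-iodo, 4α-acetoxy) | c1cc2c(c(OCc5ccccc5)c1OCc5ccccc5)O[C@H](c3ccc(OCc5ccccc5)cc3)[C@@H](I)[C@@H]2OC(C)=O | intermediate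
9 | (2R,3R,4R)-7,8-bis(benzyloxy)-2-[4-(benzyloxy)phenyl]-4-hydroxychroman-3-yl acetate (all-cis) | c1cc2c(c(OCc5ccccc5)c1OCc5ccccc5)O[C@H](c3ccc(OCc5ccccc5)cc3)[C@H](OC(C)=O)[C@@H]2O | intermediate
10 | (2R,3R,4R)-7,8-bis(benzyloxy)-2-[4-(benzyloxy)phenyl]chromane-3,4-diol (tri-O-benzyl teracacidin) | c1cc2c(c(OCc5ccccc5)c1OCc5ccccc5)O[C@H](c3ccc(OCc5ccccc5)cc3)[C@H](O)[C@@H]2O | intermediate
11 | (2R,3S,4S)-7,8-bis(benzyloxy)-2-[4-(benzyloxy)phenyl]chromane-3,4-diol (2,3-trans-3,4-cis) | c1cc2c(c(OCc5ccccc5)c1OCc5ccccc5)O[C@H](c3ccc(OCc5ccccc5)cc3)[C@@H](O)[C@H]2O | intermediate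
12 | hexa-O-benzyl oritin-(4α→6)-epioritin-4α-ol | c1cc2c(c(OCc5ccccc5)c1OCc5ccccc5)O[C@H](c3ccc(OCc5ccccc5)cc3)[C@@H](O)[C@@H]2c1cc2c(c(OCc5ccccc5)c1OCc5ccccc5)O[C@H](c3ccc(OCc5ccccc5)cc3)[C@H](O)[C@@H]2O | intermediate
13 | (2R,3S,4R)-7,8-bis(benzyloxy)-2-[4-(benzyloxy)phenyl]-3-bromochroman-4-ol (3β-bromo, 4α-hydroxy) | c1cc2c(c(OCc5ccccc5)c1OCc5ccccc5)O[C@H](c3ccc(OCc5ccccc5)cc3)[C@@H](Br)[C@@H]2O | intermediate
14 | (2R,3R,4R)-7,8-bis(benzyloxy)-2-[4-(benzyloxy)phenyl]-3,4-epoxychromane (oxirane cis to the 2-aryl group) | c1cc2c(c(OCc5ccccc5)c1OCc5ccccc5)O[C@H](c3ccc(OCc5ccccc5)cc3)[C@@H]3O[C@H]23 | intermediate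
15 | (2R,3R,4S)-7,8-bis(benzyloxy)-2-[4-(benzyloxy)phenyl]chromane-3,4-diol (2,3-cis-3,4-trans) | c1cc2c(c(OCc5ccccc5)c1OCc5ccccc5)O[C@H](c3ccc(OCc5ccccc5)cc3)[C@H](O)[C@H]2O | intermediate
16 | nona-O-benzyl epioritin-(4β→6)-oritin-(4α→6)-epioritin-4α-ol | O(Cc5ccccc5)c1ccc([C@H]2Oc3c(ccc(OCc5ccccc5)c3OCc5ccccc5)[C@H](c3cc4c(c(OCc5ccccc5)c3OCc5ccccc5)O[C@H](c3ccc(OCc5ccccc5)cc3)[C@@H](O)[C@@H]4c3cc4c(c(OCc5ccccc5)c3OCc5ccccc5)O[C@H](c3ccc(OCc5ccccc5)cc3)[C@H](O)[C@@H]4O)[C@H]2O)cc1 | intermediate
17 | epioritin-(4β→6)-oritin-(4α→6)-epioritin-4α-ol | Oc1ccc([C@H]2Oc3c(ccc(O)c3O)[C@H](c3cc4c(c(O)c3O)O[C@H](c3ccc(O)cc3)[C@@H](O)[C@@H]4c3cc4c(c(O)c3O)O[C@H](c3ccc(O)cc3)[C@H](O)[C@@H]4O)[C@H]2O)cc1 | target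

**Step count and risks**

Total steps: 11. Longest linear sequence: 9 (steps 1, 2, 3, 4, 5, 6, 8, 10, 11).

Step 5 is the most exposed. The carbonate may ionise without the metal and lose CO2 to the free ortho-quinone methide, whose thermal ring closure is racemic, and the product may be re-ionised by palladium; both processes erode the enantiomeric purity on which every later centre depends. The fallback sets out from chalcone 4 and keeps the O1–C2 ring closure, now as an intramolecular oxa-Michael addition (NaOAc, EtOH, reflux) to racemic 7,8-bis(benzyloxy)-2-[4-(benzyloxy)phenyl]chroman-4-one F1. Kinetic resolution by asymmetric transfer hydrogenation with RuCl(p-cymene)[(S,S)-TsDPEN] (or its antipode, whichever reduces the 2S ketone) in HCO2H/Et3N, stopped near half conversion, should give (2S,4S)-7,8-bis(benzyloxy)-2-[4-(benzyloxy)phenyl]chroman-4-ol F2. Brief acid-catalysed dehydration (p-TsOH cat., toluene, 40 °C) returns to the route at 7.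

Step 8, and in the same way step 10, may suffer from capture of the cation by the free 3- and 4-hydroxyls instead of C6, from self-condensation of the electrophile, and from incomplete facial selectivity at C4 of the 2,3-trans unit.

Step 6 may fail through iodination of the activated ring A by the iodine–silver couple, or through acid-induced opening of the chromene before the alkene has reacted. The fallback sets out from 15: MnO2 in CH2Cl2 should oxidise only the benzylic 4-hydroxyl to (2R,3S)-7,8-bis(benzyloxy)-2-[4-(benzyloxy)phenyl]-3-hydroxychroman-4-one F3. Reduction with NaBH4/CeCl3·7H2O at −40 °C, hydride arriving on the face opposite to the axial 3-hydroxyl and the 2-aryl group, returns to the route at 10.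

**Further compounds**

F1 | step 5 | rac-7,8-bis(benzyloxy)-2-[4-(benzyloxy)phenyl]chroman-4-one | c1cc2c(c(OCc5ccccc5)c1OCc5ccccc5)OC(c3ccc(OCc5ccccc5)cc3)CC2=O
F2 | step 5 | (2S,4S)-7,8-bis(benzyloxy)-2-[4-(benzyloxy)phenyl]chroman-4-ol | c1cc2c(c(OCc5ccccc5)c1OCc5ccccc5)O[C@H](c3ccc(OCc5ccccc5)cc3)C[C@@H]2O
F3 | step 6 | (2R,3S)-7,8-bis(benzyloxy)-2-[4-(benzyloxy)phenyl]-3-hydroxychroman-4-one | c1cc2c(c(OCc5ccccc5)c1OCc5ccccc5)O[C@H](c3ccc(OCc5ccccc5)cc3)[C@H](O)C2=O
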